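The cage is cut at C3–C28 and C5–C6, the two bonds that tie the four-carbon bridge C6–C7–C27–C28 to the quaternary carbons C3 and C5 flanking the C4 ketone. Both carbons are the prenylated ring positions of a symmetric 3,5-diprenyl-2,4,6-trihydroxybenzophenone, so one flask can dearomatise the arene by iridium-catalysed branched allylation at C3 and close the seven-membered ring C3–C4–C5–C6–C7–C27–C28 by 7-endo Michael addition of C5. This sets C3, C5, C7 and C28 and leaves C1 enolised. The partner is a geometrically pure (E)-allyl methyl carbonate bearing a methyl 2-methylene ester. Cation closure C1–C8 and a cobalt peroxidation cascade then complete the homoadamantane and the 1,2-dioxepane.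

Key step: step 4

Numbering used: trione ring C1 (benzoyl)–C2–C3–C4–C5–C9; bridge C5–C6–C7–C27–C28–C3; C8 = CMe2 between C7 and C1; C29 = CMe2 on C28; C17–C18–C19 = side chain on C3; all descriptors refer to this numbering.
Assumption: the (S,S,Sa) ligand is taken to give 28R by the usual facial model of iridium phosphoramidite allylation; should the phenolate reverse it, the antipodal ligand is used.
Assumption: C7 stays adjustable at the ester stage; if DBU equilibration favours the other C7 epimer of 9, that epimer is separated and re-equilibrated.

Step 1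
Reactants: 1 2,4,6-trihydroxybenzophenone; 2 prenyl bromide (2 equiv)
Product: 3 3,5-diprenyl-2,4,6-trihydroxybenzophenone
Conditions: KOH (5% aq.), 0 °C
Reagents that add atoms: none
Why: Direct C-alkylation of the phloroglucinolate in water, where the solvated oxygens leave the two free ring carbons as the nucleophilic sites, should stop mainly at the aromatic 3,5-dialkylated stage, and over-alkylated dearomatised by-products are removed by chromatography.

Step 2
Reactants: 4 methyl 2-(bromomethyl)acrylate; 5 (E)-3-(tributylstannyl)prop-2-en-1-ol
Product: 6 methyl (E)-6-hydroxy-2-methylenehex-4-enoate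
Conditions: Pd2(dba)3 (2.5 mol %), P(2-furyl)3 (10 mol %), THF, 50 °C
Reagents that add atoms: none
Why: Stille coupling of an allylic bromide with an alkenylstannane runs through a symmetrical 2-(methoxycarbonyl)allylpalladium species and transfers the alkenyl group with retention, so the E geometry required by the iridium step is carried in from the stannane.

Step 3
Reactants: 6 methyl (E)-6-hydroxy-2-methylenehex-4-enoate
Product: 7 methyl (E)-6-(methoxycarbonyloxy)-2-methylenehex-4-enoate
Conditions: ClCO2Me, pyridine, CH2Cl2, 0 °C
Reagents that add atoms: methyl chloroformate, COC(=O)Cl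
Why: Acylation of a primary allylic alcohol with a chloroformate gives the carbonate, and pairing a methyl carbonate with a methyl ester means the methoxide released in step 4 cannot scramble the ester.

Step 4
Reactants: 3 3,5-diprenyl-2,4,6-trihydroxybenzophenone (1.2 equiv); 7 methyl (E)-6-(methoxycarbonyloxy)-2-methylenehex-4-enoate
Product: 9 bicyclo[4.3.1]decane enol methyl ester (3S,5S,7S,28R; ester at C7, vinyl at C28, prenyl at C3 and C5, benzoyl at C1, 2-enol, 4,9-dione), via C3-allylated dearomatised dienol 8 (not isolated)
Conditions: [Ir(cod)Cl]2 (2 mol %), (S,S,Sa)-phosphoramidite (4 mol %; (Sa)-BINOL-derived, N,N-bis[(S)-1-phenylethyl]), catalyst pre-formed with n-PrNH2 and evaporated, THF, 25 °C; then DBU (2 equiv), 25 → 40 °C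
Reagents that add atoms: none
Why: Proposed new method: the cyclometalated iridium–phosphoramidite complex ionises carbonate 7 with loss of CO2 and methoxide, the methoxide deprotonates 3, and a prenyl-bearing carbon of the phenolate attacks the substituted terminus of the allyliridium unit to give dearomatised 8 (C3–C28), after which DBU generates the dienolate of 8 and its C5 adds to the acrylate terminus C6 with protonation at C7. The closest known reaction types are the iridium-catalysed asymmetric allylic dearomatisation of phenols and naphthols and the base-mediated alkylative dearomatisation–annulation of acylphloroglucinols with acrylate electrophiles, which has so far closed six-membered rings. The one ring formed, C3–C4–C5–C6–C7–C27–C28, closes by a 7-endo-trig conjugate addition. C28 is set by the catalyst through the face of the allyl unit (28R expected from the (S,S,Sa) ligand), C3 by the catalyst's pairing of that face with one of the two enantiotopic faces of a prenyl-bearing carbon, C5 by the tether, which reaches C5 only cis to the C3 chain, and C7 by protonation under DBU equilibration, the epimer with the ester turned toward C1 being carried on. The step needs C- over O-allylation, branched attack, a single allylation and ring closure through C5 and not C1: the soft phloroglucinolate carbon, the branched preference of this catalyst class, 7 as the limiting component and the low nucleophilicity of the benzoyl-bearing carbon held in a hydrogen-bonded β-tricarbonyl are relied on. No Michael addition is expected before DBU is added, because a 2-alkylacrylate is a poor acceptor for the neutral phenol.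

Step 5
Reactants: 9 bicyclo[4.3.1]decane enol methyl ester
Product: 10 tertiary alcohol (3S,5S,7S,28R; as 9 with C7–C(CH3)2OH, the new carbon being C8)
Conditions: MeMgBr (6 equiv), CeCl3 (6 equiv), THF, −78 → 0 °C
Reagents that add atoms: methylmagnesium bromide, C[Mg]Br
Why: Double addition of the organocerium reagent to the ester should be selective because the first equivalent turns the acidic enol into an enolate that masks C2, C9 and the benzoyl carbonyl, the C4 ketone sits on a one-carbon bridge between two quaternary carbons, and the weakly basic cerium reagent leaves C7 unepimerised.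

Step 6
Reactants: 10 tertiary alcohol
Product: 11 homoadamantane trione (1R,3R,5S,7S,28R; C1–C8 bond closed, 1-benzoyl, 8,8-dimethyl, 3,5-diprenyl, 28-vinyl, 2,4,9-trione)
Conditions: HCO2H/CH2Cl2 (1:4), 0 → 25 °C
Reagents that add atoms: none
Why: Ionisation of the tertiary alcohol gives the C8 cation, which alkylates the enol carbon C1 (SN1 tert-alkylation of a β-triketone enol closing the six-membered ring C1–C8–C7–C6–C5–C9); capture by enol oxygen is reversible under acid, C8 can reach C1 only on the face that carries the bridge so the configuration at C1 follows from the cage, and a tertiary alcohol ionises in formic acid faster than the prenyl or vinyl double bonds are protonated.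

Step 7
Reactants: 11 homoadamantane trione
Product: 12 28-acetyl homoadamantane trione (1R,3R,5S,7S,28S)
Conditions: PdCl2 (20 mol %), CuCl (1 equiv), O2 (1 atm), DMF/H2O (7:1), 25 °C
Reagents that add atoms: water, O
Why: Tsuji–Wacker oxidation should touch only the monosubstituted vinyl group with Markovnikov delivery of water, since trisubstituted prenyl alkenes do not undergo hydroxypalladation, no enol remains (C1 is now quaternary) to be drawn into an oxidative cyclisation, and C28 is not epimerised in this near-neutral medium.

Step 8
Reactants: 12 28-acetyl homoadamantane trione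
Product: 13 28-isopropenyl homoadamantane trione (1R,3R,5S,7S,28R)
Conditions: Ph3PCH3Br (3.0 equiv), KN(SiMe3)2 (2.8 equiv), THF, 0 °C; then 12, 0 → 25 °C
Reagents that add atoms: methyltriphenylphosphonium bromide, C[P+](c1ccccc1)(c1ccccc1)c1ccccc1.[Br-]
Why: Wittig methylenation should take the only accessible carbonyl group, because the ring ketones C2, C4 and C9 each lie between two quaternary carbons and the benzoyl ketone sits on quaternary C1; the ylide is made with a deficit of base so that no amide attacks the non-enolisable triketone, and the C28 methine next to quaternary C3 is too shielded to be deprotonated.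

Step 9
Reactants: 13 28-isopropenyl homoadamantane trione
Product: 14 19-O-triethylsilyl peroxide of the target (1R,3R,5S,7S,18S,28S)
Conditions: Co(acac)2 (20 mol %), Et3SiH (2.5 equiv), O2 (1 atm), ClCH2CH2Cl, 25 °C
Reagents that add atoms: dioxygen, O=O; triethylsilane, CC[SiH](CC)CC
Why: In this Mukaiyama–Isayama hydroperoxysilylation a cobalt hydride transfers a hydrogen atom to the 1,1-disubstituted alkene (faster than to the trisubstituted prenyl groups), the C29 radical takes up O2, the peroxyl radical adds 7-exo-trig to C18 of the prenyl group on the neighbouring carbon C3, and the C19 radical takes up a second O2 and is reduced to the silyl peroxide, as in known hydrogen-atom-transfer peroxyl cyclisations to 1,2-dioxanes and 1,2-dioxepanes; C18 is set by the substrate, closure through the twist-chair in which the O–O unit runs past the C4 carbonyl side and the C19 terminus points away from the cage giving 18S, which is an expectation and not secured.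

Step 10
Reactants: 14 19-O-triethylsilyl peroxide
Product: 15 target hydroperoxide (1R,3R,5S,7S,18S,28S)
Conditions: HCl (cat.), MeOH, 0 °C
Reagents that add atoms: none
Why: Acid-catalysed methanolysis of the labile Si–O bond of a silyl peroxide frees the hydroperoxide, and the brief cold exposure should leave the dialkyl peroxide, the ketones and the prenyl group untouched.

Compound list
1 | 2,4,6-trihydroxybenzophenone | O=C(c1ccccc1)c1c(O)cc(O)cc1O | starting material
2 | prenyl bromide (1-bromo-3-methylbut-2-ene) | CC(C)=CCBr | starting material
3 | 3,5-diprenyl-2,4,6-trihydroxybenzophenone | CC(C)=CCc1c(O)c(CC=C(C)C)c(O)c(C(=O)c2ccccc2)c1O | intermediate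
4 | methyl 2-(bromomethyl)acrylate | C=C(CBr)C(=O)OC | starting material
5 | (E)-3-(tributylstannyl)prop-2-en-1-ol | CCCC[Sn](CCCC)(CCCC)/C=C/CO | starting material
6 | methyl (E)-6-hydroxy-2-methylenehex-4-enoate | C=C(C(=O)OC)C/C=C/CO | intermediate
7 | methyl (E)-6-(methoxycarbonyloxy)-2-methylenehex-4-enoate | C=C(C(=O)OC)C/C=C/COC(=O)OC | intermediate
8 | C3-allylated dearomatised dienol (3S,28R): C3 carries prenyl and CH(CH=CH2)CH2C(=CH2)CO2Me, C5 prenyl, C1 benzoyl; not isolated | CC(C)=CC[C@@]1([C@@H](C=C)CC(=C)C(=O)OC)C(=O)C(CC=C(C)C)=C(O)C(C(=O)c2ccccc2)=C1O | intermediate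
9 | methyl (3S,5S,7S,28R)-1-benzoyl-2-hydroxy-4,9-dioxo-3,5-diprenyl-28-vinylbicyclo[4.3.1]dec-1-ene-7-carboxylate | CC(C)=CC[C@]12C[C@@H](C(=O)OC)C[C@H](C=C)[C@](CC=C(C)C)(C1=O)C(O)=C(C(=O)c1ccccc1)C2=O | intermediate
10 | (3S,5S,7S,28R)-tertiary alcohol: 9 with C7–C(CH3)2OH in place of the ester | CC(C)=CC[C@]12C[C@@H](C(C)(C)O)C[C@H](C=C)[C@](CC=C(C)C)(C1=O)C(O)=C(C(=O)c1ccccc1)C2=O | intermediate
11 | (1R,3R,5S,7S,28R)-1-benzoyl-8,8-dimethyl-3,5-diprenyl-28-vinylhomoadamantane-2,4,9-trione | CC(C)=CC[C@]12C[C@@H]3C[C@H](C=C)[C@](CC=C(C)C)(C1=O)C(=O)[C@](C(=O)c1ccccc1)(C2=O)C3(C)C | intermediate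
12 | (1R,3R,5S,7S,28S)-28-acetyl analogue of 11 | CC(C)=CC[C@]12C[C@@H]3C[C@H](C(C)=O)[C@](CC=C(C)C)(C1=O)C(=O)[C@](C(=O)c1ccccc1)(C2=O)C3(C)C | intermediate
13 | (1R,3R,5S,7S,28R)-28-isopropenyl analogue of 11 | CC(C)=CC[C@]12C[C@@H]3C[C@H](C(C)=C)[C@](CC=C(C)C)(C1=O)C(=O)[C@](C(=O)c1ccccc1)(C2=O)C3(C)C | intermediate
14 | (1R,3R,5S,7S,18S,28S)-19-O-triethylsilyl peroxide of 15 | CC(C)=CC[C@]12C[C@@H]3C[C@@H]4C(C)(C)OO[C@H](C(C)(C)OO[Si](CC)(CC)CC)C[C@@]4(C1=O)C(=O)[C@](C(=O)c1ccccc1)(C2=O)C3(C)C | intermediate
15 | (1R,3R,5S,7S,18S,28S)-1-benzoyl-8,8-dimethyl-5-prenylhomoadamantane-2,4,9-trione fused at C3/C28 to a 1,2-dioxepane (C3–C17–C18–O–O–C29–C28, gem-dimethyl at C29) bearing 2-hydroperoxypropan-2-yl at C18 | CC(C)=CC[C@]12C[C@@H]3C[C@@H]4C(C)(C)OO[C@H](C(C)(C)OO)C[C@@]4(C1=O)C(=O)[C@](C(=O)c1ccccc1)(C2=O)C3(C)C | target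

Total steps: 10. Longest linear sequence: 9 steps (4 → 6 → 7 → 9 → 10 → 11 → 12 → 13 → 14 → 15).

Steps most likely to fail

Step 4. The phenolate may be allylated on oxygen or at the mismatched enantiotopic face (poor diastereocontrol at C3), a second allylation at C5 may outrun ring closure, or the 7-endo addition may stall. The fallback uses known reactions, sets out from 4 and 3 and comes back at 9. Copper-mediated coupling of 4 with prop-2-yn-1-ol (CuI, K2CO3, NaI, DMF) should give methyl 6-hydroxy-2-methylenehex-4-ynoate F1, and semihydrogenation over Pd/CaCO3 poisoned with Pb(OAc)2 and quinoline should give methyl (Z)-6-hydroxy-2-methylenehex-4-enoate F2. Mitsunobu etherification of 3 at its non-chelated 4-hydroxyl (PPh3, DIAD, THF) should give the aryl (Z)-allyl ether F3. Aromatic Claisen rearrangement (toluene, 110 °C) carries the allyl unit to a prenyl-bearing ortho carbon with allylic transposition, which guarantees the branched C3–C28 bond. The Z ether is chosen because its chair transition state leads to the required relative configuration at C3 and C28, whereas the E ether would give the C28 epimer. This gives racemic 8, that is 8 together with its enantiomer ent-8 F4. DBU then closes the ring as in step 4 to racemic 9, that is 9 and its enantiomer ent-9 F5, and preparative chromatography on a chiral stationary phase should give 9.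

Step 9. The C29 peroxyl radical may be reduced before it closes the ring, it may add to the wrong face of C18, or the C5 prenyl group may be hydroperoxysilylated as well. The fallback sets out from 13 and comes back at 15. The same cobalt conditions run concentrated with excess silane, where trapping outruns cyclisation, should give the open-chain C29 triethylsilyl peroxide F6, and HCl (cat.) in MeOH should give the tertiary C29 hydroperoxide F7. A peroxyl radical chain cyclisation under O2 started by di-tert-butyl hyponitrite (benzene, 40 °C), a known route from unsaturated hydroperoxides to cyclic peroxides, then closes the dioxepane with no reductant present. Chain-carrying hydrogen transfer gives 15 directly, and any 18-epimer is removed by chromatography.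

Step 6. A prenyl double bond may be protonated and captured by the enol oxygen, or the C8 cation may be captured lastingly on oxygen instead of at C1. The fallback sets out from 10 and comes back at 11. Silylation (TMSOTf, Et3N, CH2Cl2, −78 °C) should give the bis(trimethylsilyl) derivative F8, a silyl enol ether at O2 and a silyl ether at the C8 oxygen. Catalytic TMSOTf with 2,6-di-tert-butyl-4-methylpyridine (CH2Cl2, −78 → −20 °C) ionises the tertiary silyl ether, and the silyl enol ether is alkylated at C1 under proton-free conditions (tert-alkylation of a silyl enol ether) to give 11.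

Further compounds
F1 | step 4 | methyl 6-hydroxy-2-methylenehex-4-ynoate | C=C(C(=O)OC)CC#CCO
F2 | step 4 | methyl (Z)-6-hydroxy-2-methylenehex-4-enoate | C=C(C(=O)OC)C/C=C\CO
F3 | step 4 | 4-O-[(Z)-5-(methoxycarbonyl)hexa-2,5-dienyl] ether of 3 | C=C(C(=O)OC)C/C=C\COc1c(CC=C(C)C)c(O)c(C(=O)c2ccccc2)c(O)c1CC=C(C)C
F4 | step 4 | ent-8 (3R,28S) | CC(C)=CC[C@]1([C@H](C=C)CC(=C)C(=O)OC)C(=O)C(CC=C(C)C)=C(O)C(C(=O)c2ccccc2)=C1O
F5 | step 4 | ent-9 (3R,5R,7R,28S) | CC(C)=CC[C@@]12C[C@H](C(=O)OC)C[C@@H](C=C)[C@@](CC=C(C)C)(C1=O)C(O)=C(C(=O)c1ccccc1)C2=O
F6 | step 9 | open-chain C29 triethylsilyl peroxide (1R,3R,5S,7S,28S) | CC(C)=CC[C@]12C[C@@H]3C[C@H](C(C)(C)OO[Si](CC)(CC)CC)[C@](CC=C(C)C)(C1=O)C(=O)[C@](C(=O)c1ccccc1)(C2=O)C3(C)C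
F7 | step 9 | open-chain C29 hydroperoxide (1R,3R,5S,7S,28S) | CC(C)=CC[C@]12C[C@@H]3C[C@H](C(C)(C)OO)[C@](CC=C(C)C)(C1=O)C(=O)[C@](C(=O)c1ccccc1)(C2=O)C3(C)C
F8 | step 6 | bis(trimethylsilyl) derivative of 10 (2-O-silyl enol ether, C8 silyl ether) | CC(C)=CC[C@]12C[C@@H](C(C)(C)O[Si](C)(C)C)C[C@H](C=C)[C@](CC=C(C)C)(C1=O)C(O[Si](C)(C)C)=C(C(=O)c1ccccc1)C2=O
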